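The data are simulated on assumed constants, and the scatter is random.

Late readings say most here, so I list the flasks and then work from the last row of each run, using the fraction of starting material left and not the fraction made.

| setting | dawn | summer | spring | midnight | noon |
|---|---|---|---|---|---|
| starting material | 0.120 M | 0.0480 M | 0.0600 M | 0.120 M | 0.120 M |
| coupling partner | 0.132 M | 0.0600 M | 0.132 M | 0.132 M | 0.660 M |
| target |  |  |  | 0.0360 M |  |
| time |  |  |  |  | 19 min |

| dawn run: time / min | dawn run: [starting material] / M | summer run: time / min | summer run: [starting material] / M | spring run: time / min | spring run: [starting material] / M | midnight run: time / min | midnight run: [starting material] / M |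
|---|---|---|---|---|---|---|---|
| 0.68 | 0.1169 | 0.68 | 0.0476 | 0.68 | 0.0592 | 0.68 | 0.1168 |
| 2.1 | 0.1115 | 2.1 | 0.0460 | 2.1 | 0.0556 | 2.1 | 0.1121 |
| 4.0 | 0.1050 | 4.0 | 0.0437 | 4.0 | 0.0528 | 4.0 | 0.1065 |
| 6.3 | 0.0998 | 6.3 | 0.0433 | 6.3 | 0.0502 | 6.3 | 0.1003 |
| 9.0 | 0.0948 | 9.0 | 0.0418 | 9.0 | 0.0472 | 9.0 | 0.0965 |
| 12 | 0.0901 | 12 | 0.0409 | 12 | 0.0444 | 12 | 0.0937 |
| 15 | 0.0873 | 15 | 0.0395 | 15 | 0.0426 | 15 | 0.0908 |
| 19 | 0.0833 | 19 | 0.0376 | 19 | 0.0414 | 19 | 0.0884 |

(readings scatter by 4 × 10⁻⁴ M)

- reaction order in [starting material] at the outset, round the charge of the dawn run, defined at two percent of the starting material turned into target (one fixed amount of target, the same in the runs compared)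
- reaction order in [coupling partner] at the outset, round the charge of the dawn run, defined at two percent of the starting material turned into target
- starting material in the noon run at 19 min, as a share of the starting material charged

- Overall: starting material + coupling partner -> target.
- Constant volume, constant temperature.
- An order is taken over about fifteen percent of the charge, up and down.

I call the toll of a run minus the natural logarithm of its fraction left, so that tolls add where fractions multiply. At 19 min the toll is 0.365 in the dawn run and 0.371 in the spring run, which holds half the starting material and the same coupling partner. The difference lies within the scatter, so I take the order in starting material as close to one. Their mean is 0.368, and the summer run, with 0.0600 M of coupling partner, pays 0.244, which is less.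

Two charges of coupling partner give a line, so at this fixed time my ledger has two entries. One is the toll per molar of coupling partner charged, 1.72 M⁻¹. The other remains when that charge is taken to zero, 0.141.

In the noon run the starting material is the limiting reagent, 0.120 M against 0.660 M. The first entry keeps 32.1% of it, and the second keeps 86.8% of that. The books close at 27.9% left at 19 min, which is 0.0335 M left and 0.0865 M gone. This line rests on two charges and is stretched to 5.00 times the dawn charge of coupling partner, and one standard deviation on the last summer reading, acting on both entries, shifts the noon toll by 0.0780.

The forecast gives orders of 0.95 and 0.6 and leaves 46%, calling the effect of coupling partner “probably a saturating dependence”. I differ from it by leaving less.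

The noon run gives 27.9% left at 19 min, and the orders at the outset are 1.1 in starting material and 1.1 in coupling partner.

    starting material + coupling partner ⇌ target (0.2526 M⁻¹ min⁻¹, 0.007980 min⁻¹)
    coupling partner → lost reagent (0.08760 min⁻¹)
    starting material → decomposed substrate (0.006180 min⁻¹)

The midnight run is charged like the dawn run, with 0.0360 M of target besides. Its 0.132 M of coupling partner, at 1.72 M⁻¹, plus the second entry of 0.141, gives a toll of 0.368, or 69.2% left. Its last reading shows a toll of 0.306, or 73.7% left.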